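**Plan**
- Numbering (daucane type): C1 = ring-fusion carbon bearing CH3 (its face is β), C2/C3 = ring CH2, C4 = isopropyl carbinol, C5 = ring-fusion CH (α-H), C6 = anisoate carbon, C7 = CH2, C8 = alkene carbon bearing CH3 (C14), C9 = alkene CH, C10 = angelate carbon.
- Retrosynthesis: remove both acyl groups, return C10 to a ketone and the C8=C9 alkene to an exocyclic C8=C14 methylene, then cut C6–C7 and C9–C10. The carbinol carbons C6 and C10 sit on the adjacent cyclopentane carbons C5 and C1 and are linked only through C7–C8–C9, so the seven-membered ring is a trans-1,2-diformylcyclopentane plus a 2-methylenepropane-1,3-diyl bis-silane.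
- Forward: the five-membered ring first (a cyclopentenone that already carries C10 as an acetal; methyl onto C1, C6 onto the trapped enolate, isopropyl onto C4), then the seven-membered ring in one double Hosomi–Sakurai annulation, then oxidation, alkene migration and reduction at C10 and the second ester.
- Stereochemistry: C1 from a ligand-controlled copper-catalysed methyl addition; C5 trans to the bulky C1 acetal (kinetic and thermodynamic); C4 by addition anti to the C5 substituent; C6 by titanium chelation to the C4 ether oxygen; C10 by CBS reduction supported by the ring; the Z-alkene from angelic acid.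

Key step: step 9

Remark: in this numbering the target is 1S,4R,5S,6S,10R (1β-CH3, 4β-OH, 5α-H, 6α- and 10α-acyloxy).
Remark: the C10 carbinol of 16, 17 and 19 is written 10α (cis to O6, as a titanium-bridged closure would give); the 10β epimer would serve equally, because C10 is a ketone in 20.
Remark: C10 is carried as a dimethyl acetal from the start because a vinyl or ester group on C1 is no larger than the methyl and would not steer C6 to the required face.

Step 1
Reactants: 1 but-3-en-2-one (methyl vinyl ketone); 2 2,2-dimethoxyacetaldehyde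
Product: 3 1,1-dimethoxyhexane-2,5-dione
Conditions: 3-benzyl-5-(2-hydroxyethyl)-4-methylthiazolium chloride (10 mol %), Et3N, EtOH, 75 °C
Reagents that add atoms: none
Why: Stetter reaction, in which the thiazolium-derived acyl anion equivalent of the non-enolisable aldehyde 2 adds 1,4 to the enone 1 and gives the 1,4-diketone without creating a stereocentre.

Step 2
Reactants: 3 1,1-dimethoxyhexane-2,5-dione
Product: 4 3-(dimethoxymethyl)cyclopent-2-en-1-one
Conditions: aq. NaOH (0.5 M), EtOH, reflux
Reagents that add atoms: none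
Why: Intramolecular aldol condensation, in which only the methyl-ketone enolate can reach the activated dialkoxy ketone through a five-membered ring, so that dehydration should give a single 3-substituted cyclopentenone with the base-stable acetal intact.

Step 3
Reactants: 4 3-(dimethoxymethyl)cyclopent-2-en-1-one
Product: 6 triethyl{[(3S)-3-(dimethoxymethyl)-3-methylcyclopent-1-en-1-yl]oxy}silane, via dimethylaluminium enolate 5 (not isolated)
Conditions: Me3Al, Cu(OTf)2 (5 mol %), chiral sulfonate-bearing N-heterocyclic carbene ligand (5 mol %, enantiomer chosen for Re-face delivery at the β-carbon), THF, −78 °C; then Et3SiOTf, −78 °C → rt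
Reagents that add atoms: trimethylaluminium, C[Al](C)C; triethylsilyl trifluoromethanesulfonate, CC[Si](CC)(CC)OS(=O)(=O)C(F)(F)F
Why: Copper-catalysed asymmetric conjugate addition of Me3Al to a β-substituted cyclopentenone, an established way to methyl-bearing quaternary carbons in five-membered rings, in which the chiral ligand sets C1 as S and O-silylation of the aluminium enolate fixes the enolate regiochemistry toward C5.

Step 4
Reactants: 6 triethyl{[(3S)-3-(dimethoxymethyl)-3-methylcyclopent-1-en-1-yl]oxy}silane; 7 trimethyl orthoformate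
Product: 8 (2S,3S)-2,3-bis(dimethoxymethyl)-3-methylcyclopentan-1-one
Conditions: TMSOTf (10 mol %), CH2Cl2, −78 °C; Et3N quench
Reagents that add atoms: none
Why: Mukaiyama-type condensation of the enol silane with the dimethoxycarbenium ion from 7, which should enter C5 anti to the branched acetal on the neighbouring quaternary C1 (syn to the small methyl), while the epimerisable C5 also prefers this trans arrangement of the two acetal groups at equilibrium.

Step 5
Reactants: 8 (2S,3S)-2,3-bis(dimethoxymethyl)-3-methylcyclopentan-1-one; 9 isopropylmagnesium chloride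
Product: 10 (1R,2R,3S)-2,3-bis(dimethoxymethyl)-3-methyl-1-(propan-2-yl)cyclopentan-1-ol
Conditions: CeCl3, THF, −78 → 0 °C; aq. NH4Cl
Reagents that add atoms: none
Why: 1,2-Addition of an organocerium reagent (which suppresses enolisation and β-hydride reduction) to the cyclopentanone from the α face, anti to the adjacent C5 acetal, so that the new C4 hydroxyl is β and cis to C6.

Step 6
Reactants: 10 (1R,2R,3S)-2,3-bis(dimethoxymethyl)-3-methyl-1-(propan-2-yl)cyclopentan-1-ol
Product: 11 (1S,2R,3R)-1,2-bis(dimethoxymethyl)-3-(methoxymethoxy)-1-methyl-3-(propan-2-yl)cyclopentane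
Conditions: KN(SiMe3)2, THF, −78 °C; MOMCl, → 0 °C
Reagents that add atoms: chloromethyl methyl ether (MOMCl), COCCl
Why: Williamson-type O-alkylation of the potassium tertiary alkoxide with the very reactive MOMCl, which masks the β-hydroxyl before the aldehydes appear (no retro-aldol) and supplies an ether oxygen able to chelate titanium in step 9.

Step 7
Reactants: 11 (1S,2R,3R)-1,2-bis(dimethoxymethyl)-3-(methoxymethoxy)-1-methyl-3-(propan-2-yl)cyclopentane
Product: 12 (1S,2R,3R)-3-(methoxymethoxy)-1-methyl-3-(propan-2-yl)cyclopentane-1,2-dicarbaldehyde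
Conditions: PPTS (cat.), acetone/H2O (9:1), 50 °C; used crude
Reagents that add atoms: water, O
Why: Acid-catalysed acetal hydrolysis under conditions too mild for the MOM ether, in which C5 becomes epimerisable but the trans-dialdehyde with C6 anti to the C4 isopropyl group is the more stable isomer, so the configuration should hold.

Step 8
Reactants: 13 3-chloro-2-(chloromethyl)prop-1-ene
Product: 14 trimethyl{2-[(trimethylsilyl)methyl]prop-2-en-1-yl}silane
Conditions: Mg, Me3SiCl, THF, reflux
Reagents that add atoms: chlorotrimethylsilane, C[Si](C)(C)Cl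
Why: Barbier-type in situ Grignard formation and silylation at both allylic chlorides, the usual entry to this bis-allylsilane conjunctive reagent.

Step 9
Reactants: 12 (1S,2R,3R)-3-(methoxymethoxy)-1-methyl-3-(propan-2-yl)cyclopentane-1,2-dicarbaldehyde; 14 trimethyl{2-[(trimethylsilyl)methyl]prop-2-en-1-yl}silane
Product: 16 4β-(methoxymethoxy)dauc-8(14)-ene-6α,10α-diol, via C6 trichlorotitanium alkoxide 15 (not isolated)
Conditions: TiCl4 (2.2 equiv), CH2Cl2 (0.01 M), −78 °C, slow addition of 14 (1.05 equiv), → −40 °C; aq. NaHCO3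
Reagents that add atoms: none
Why: TiCl4 binds the C4 MOM oxygen and the C6 formyl oxygen (cis on the ring) in a six-membered chelate, so the first Hosomi–Sakurai addition of 14 takes place at C6 from the open face of that chelate (the side of H5, away from the C1 methyl) and loss of Me3SiCl leaves the new allylsilane 15. A second equivalent of TiCl4 activates the neopentyl C10 aldehyde, the tethered allylsilane terminus (the future C9) attacks it, and the second silicon departs to leave the exocyclic methylene on C8. The closest known reaction type is the Lewis-acid (3+4) annulation of 1,4-dicarbonyl compounds with 2-(silylmethyl)allyl conjunctive reagents. The seven-membered ring closes in a 7-exo-trig mode with respect to the C10 carbonyl. C6 (α-carbinol, S) is controlled by the C4 oxygen through the chelate, whereas C10 is expected cis to O6 through a titanium bridge but needs no control because it is oxidised in step 12. The step needs ring closure to outrun a second intermolecular allylation and bridged-ether formation; one equivalent of 14 at high dilution serves the first need, and the trans formyl groups, which would have to pass through a trans-fused bicyclic oxocarbenium ion, serve the second.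

Step 10
Reactants: 16 4β-(methoxymethoxy)dauc-8(14)-ene-6α,10α-diol
Product: 17 dauc-8(14)-ene-4β,6α,10α-triol
Conditions: ZnBr2, n-PrSH, CH2Cl2, 0 °C
Reagents that add atoms: none
Why: Lewis acid and thiol cleavage of the MOM ether, in which ZnBr2 activates the acetal and the thiol captures the methoxymethyl cation so that no cyclic formal with O6 can form, freeing the 4β-hydroxyl without touching the alkene.

Step 11
Reactants: 17 dauc-8(14)-ene-4β,6α,10α-triol; 18 4-methoxybenzoyl chloride
Product: 19 6α-(4-methoxybenzoyloxy)dauc-8(14)-ene-4β,10α-diol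
Conditions: pyridine, DMAP (cat.), CH2Cl2, −20 → 0 °C
Reagents that add atoms: none
Why: Site-selective acylation under nucleophilic catalysis, in which the C6 hydroxyl (flanked by CH and CH2 and close to the 4β-OH) should react before the neopentyl C10 hydroxyl next to quaternary C1 and the inert tertiary C4 hydroxyl, with retention at C6.

Step 12
Reactants: 19 6α-(4-methoxybenzoyloxy)dauc-8(14)-ene-4β,10α-diol
Product: 20 4β-hydroxy-6α-(4-methoxybenzoyloxy)dauc-8(14)-en-10-one
Conditions: Dess–Martin periodinane, CH2Cl2, 0 °C → rt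
Reagents that add atoms: none
Why: Dess–Martin oxidation of the only secondary alcohol left, on which either C10 epimer converges, while the tertiary alcohol and the ester are inert.

Step 13
Reactants: 20 4β-hydroxy-6α-(4-methoxybenzoyloxy)dauc-8(14)-en-10-one
Product: 21 4β-hydroxy-6α-(4-methoxybenzoyloxy)dauc-8-en-10-one
Conditions: DBU (0.1 equiv), CH2Cl2, 0 °C
Reagents that add atoms: none
Why: Base-catalysed prototropic isomerisation through the C9 dienolate, in which conjugation is possible only toward C9 (C1 is quaternary and C7 is insulated from the carbonyl), so the C8=C9 enone should result, and catalytic base at low temperature avoids γ-deprotonation at C7 and loss of the anisoate.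

Step 14
Reactants: 21 4β-hydroxy-6α-(4-methoxybenzoyloxy)dauc-8-en-10-one
Product: 22 6α-(4-methoxybenzoyloxy)dauc-8-ene-4β,10α-diol
Conditions: (S)-2-methyl-CBS-oxazaborolidine (0.5 equiv), BH3·SMe2, THF, −30 °C; MeOH
Reagents that add atoms: none
Why: Corey–Bakshi–Shibata 1,2-reduction, in which the (S)-catalyst, reading quaternary C1 as the large and the C9 vinyl CH as the small substituent, should deliver hydride to give the 10R (10α) alcohol, in line with the substrate's own bias for attack anti to the C1–C5 bond, which stands roughly perpendicular to the carbonyl plane in the trans-fused ring.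

Step 15
Reactants: 22 6α-(4-methoxybenzoyloxy)dauc-8-ene-4β,10α-diol; 23 angelic acid [(Z)-2-methylbut-2-enoic acid]
Product: 25 10α-angeloyloxy-6α-(4-methoxybenzoyloxy)dauc-8-en-4β-ol (target), via angeloyl 2,4,6-trichlorobenzoyl anhydride 24 (not isolated)
Conditions: 2,4,6-trichlorobenzoyl chloride, Et3N, toluene, rt; then 22, 75 °C
Reagents that add atoms: none
Why: Yamaguchi esterification, in which the hindered allylic C10 alcohol attacks the less shielded angeloyl carbonyl of 24, the absence of a nucleophilic amine catalyst keeps the Z geometry, the tertiary C4 hydroxyl is too hindered to compete and C10 keeps its configuration.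

**Compound list**
1 | but-3-en-2-one (methyl vinyl ketone) | CC(=O)C=C | starting material
2 | 2,2-dimethoxyacetaldehyde | COC(OC)C=O | starting material
3 | 1,1-dimethoxyhexane-2,5-dione | CC(=O)CCC(=O)C(OC)OC | intermediate
4 | 3-(dimethoxymethyl)cyclopent-2-en-1-one | COC(OC)C1=CC(=O)CC1 | intermediate
5 | dimethylaluminium (3S)-3-(dimethoxymethyl)-3-methylcyclopent-1-en-1-olate (formed in the flask) | COC(OC)[C@@]1(C)CCC(O[Al](C)C)=C1 | intermediate
6 | triethyl{[(3S)-3-(dimethoxymethyl)-3-methylcyclopent-1-en-1-yl]oxy}silane | COC(OC)[C@@]1(C)CCC(O[Si](CC)(CC)CC)=C1 | intermediate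
7 | trimethyl orthoformate | COC(OC)OC | starting material
8 | (2S,3S)-2,3-bis(dimethoxymethyl)-3-methylcyclopentan-1-one (acetal groups trans) | COC(OC)[C@@]1(C)CCC(=O)[C@@H]1C(OC)OC | intermediate
9 | isopropylmagnesium chloride | CC(C)[Mg]Cl | starting material
10 | (1R,2R,3S)-2,3-bis(dimethoxymethyl)-3-methyl-1-(propan-2-yl)cyclopentan-1-ol (OH cis to the C2 acetal) | COC(OC)[C@@]1(C)CC[C@@](O)(C(C)C)[C@@H]1C(OC)OC | intermediate
11 | (1S,2R,3R)-1,2-bis(dimethoxymethyl)-3-(methoxymethoxy)-1-methyl-3-(propan-2-yl)cyclopentane | COC(OC)[C@@]1(C)CC[C@@](OCOC)(C(C)C)[C@@H]1C(OC)OC | intermediate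
12 | (1S,2R,3R)-3-(methoxymethoxy)-1-methyl-3-(propan-2-yl)cyclopentane-1,2-dicarbaldehyde (trans-dialdehyde) | O=C[C@@]1(C)CC[C@@](OCOC)(C(C)C)[C@@H]1C=O | intermediate
13 | 3-chloro-2-(chloromethyl)prop-1-ene | C=C(CCl)CCl | starting material
14 | trimethyl{2-[(trimethylsilyl)methyl]prop-2-en-1-yl}silane | C=C(C[Si](C)(C)C)C[Si](C)(C)C | intermediate
15 | C6 mono-adduct: 6α-trichlorotitanium alkoxide carrying the 2-[(trimethylsilyl)methyl]allyl chain on C6, C10 aldehyde intact (formed in the flask) | O=C[C@@]1(C)CC[C@@](OCOC)(C(C)C)[C@@H]1[C@@H](O[Ti](Cl)(Cl)Cl)CC(=C)C[Si](C)(C)C | intermediate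
16 | 4β-(methoxymethoxy)dauc-8(14)-ene-6α,10α-diol (1S,4R,5S,6S,10R; trans-fused) | O[C@@H]1CC(=C)C[C@H](O)[C@@H]2[C@]1(C)CC[C@@]2(OCOC)C(C)C | intermediate
17 | dauc-8(14)-ene-4β,6α,10α-triol | O[C@@H]1CC(=C)C[C@H](O)[C@@H]2[C@]1(C)CC[C@@]2(O)C(C)C | intermediate
18 | 4-methoxybenzoyl chloride | COc1ccc(cc1)C(Cl)=O | starting material
19 | 6α-(4-methoxybenzoyloxy)dauc-8(14)-ene-4β,10α-diol | O[C@@H]1CC(=C)C[C@H](OC(=O)c3ccc(OC)cc3)[C@@H]2[C@]1(C)CC[C@@]2(O)C(C)C | intermediate
20 | 4β-hydroxy-6α-(4-methoxybenzoyloxy)dauc-8(14)-en-10-one | O=C1CC(=C)C[C@H](OC(=O)c3ccc(OC)cc3)[C@@H]2[C@]1(C)CC[C@@]2(O)C(C)C | intermediate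
21 | 4β-hydroxy-6α-(4-methoxybenzoyloxy)dauc-8-en-10-one | O=C1C=C(C)C[C@H](OC(=O)c3ccc(OC)cc3)[C@@H]2[C@]1(C)CC[C@@]2(O)C(C)C | intermediate
22 | 6α-(4-methoxybenzoyloxy)dauc-8-ene-4β,10α-diol | O[C@@H]1C=C(C)C[C@H](OC(=O)c3ccc(OC)cc3)[C@@H]2[C@]1(C)CC[C@@]2(O)C(C)C | intermediate
23 | angelic acid, (Z)-2-methylbut-2-enoic acid | C/C=C(/C)C(=O)O | starting material
24 | angeloyl 2,4,6-trichlorobenzoyl anhydride (formed in the flask) | C/C=C(/C)C(=O)OC(=O)c1c(Cl)cc(Cl)cc1Cl | intermediate
25 | 10α-angeloyloxy-6α-(4-methoxybenzoyloxy)dauc-8-en-4β-ol, (1S,4R,5S,6S,10R), CNP0168729.1 | C/C=C(/C)C(=O)O[C@@H]1C=C(C)C[C@H](OC(=O)c2ccc(OC)cc2)[C@@H]2[C@]1(C)CC[C@@]2(O)C(C)C | target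

**Step count**
Total: 15 steps. Longest linear sequence: 14 steps (steps 1–7 and 9–15, from 1 and 2 to 25); step 8 is a one-step side branch.

**Steps most likely to fail**

Step 9. The mono-adduct may be consumed by a second intermolecular allylation or by oligomerisation instead of closing the ring, and the facial selectivity at C6 would be poor if the chelate does not form. The fallback sets out from 12 and splits the annulation into two operations with a reagent whose two ends differ in reactivity. Commercial 3-chloro-2-[(trimethylsilyl)methyl]prop-1-ene and Bu3SnLi give tributyl{2-[(trimethylsilyl)methyl]prop-2-en-1-yl}stannane F1. Its stannane end is added to the C6 aldehyde of 12 under MgBr2·OEt2 chelation control (CH2Cl2, −20 °C), conditions that leave the allylsilane end untouched, to give the isolable 6α-hydroxy allylsilane aldehyde F2. F2 is then closed onto the C10 aldehyde by an intramolecular Hosomi–Sakurai reaction (TiCl4, CH2Cl2, −78 °C, high dilution), which returns to the route at 16.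

Step 3. Addition to the branched β-substituent may be slow or poorly enantioselective. The fallback sets out from 4 and moves the stereocontrol to a carbinol that directs a cyclopropanation. CBS reduction of 4 with the (R)-oxazaborolidine and BH3·SMe2 should give (1S)-3-(dimethoxymethyl)cyclopent-2-en-1-ol F3. Hydroxyl-directed Simmons–Smith cyclopropanation (Et2Zn, CH2I2, CH2Cl2, 0 °C) on the face of the hydroxyl gives (1R,2S,5R)-5-(dimethoxymethyl)bicyclo[3.1.0]hexan-2-ol F4. Dess–Martin oxidation gives (1R,5R)-5-(dimethoxymethyl)bicyclo[3.1.0]hexan-2-one F5. Reductive opening of the exocyclic cyclopropane bond (Li, NH3/THF, −78 °C) turns the cyclopropane CH2 into the C1 methyl and leaves the lithium enolate toward C5, which is silylated with Et3SiCl/Et3N to rejoin the route at 6.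

Step 11. Site selectivity between the C6 and C10 hydroxyls may be insufficient, leading to acylation at C10 or at both positions. The fallback sets out from 17 and postpones the anisoate until C10 is finished.
- tBu2Si(OTf)2 and 2,6-lutidine bridge the only 1,3-diol to give the 4β,6α-O-(di-tert-butylsilanediyl) 10α-alcohol F6.
- Dess–Martin oxidation gives the silylene-protected dauc-8(14)-en-10-one F7.
- DBU gives the silylene-protected dauc-8-en-10-one F8.
- CBS reduction as in step 14 gives the silylene-protected dauc-8-en-10α-ol F9.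
- Yamaguchi angeloylation as in step 15 gives the silylene-protected 10α-angelate F10.
- HF·pyridine (THF, 0 °C) releases 10α-angeloyloxydauc-8-ene-4β,6α-diol F11.
- 4-Methoxybenzoyl chloride (18), pyridine and DMAP acylate the one secondary hydroxyl left, which arrives at the target 25.

**Further compounds**
F1 | step 9 | tributyl{2-[(trimethylsilyl)methyl]prop-2-en-1-yl}stannane | CCCC[Sn](CCCC)(CCCC)CC(=C)C[Si](C)(C)C
F2 | step 9 | 6α-hydroxy allylsilane aldehyde (free alcohol of 15; C10 aldehyde intact) | O=C[C@@]1(C)CC[C@@](OCOC)(C(C)C)[C@@H]1[C@@H](O)CC(=C)C[Si](C)(C)C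
F3 | step 3 | (1S)-3-(dimethoxymethyl)cyclopent-2-en-1-ol | COC(OC)C1=C[C@@H](O)CC1
F4 | step 3 | (1R,2S,5R)-5-(dimethoxymethyl)bicyclo[3.1.0]hexan-2-ol (cyclopropane cis to OH) | COC(OC)[C@@]12CC[C@H](O)[C@@H]1C2
F5 | step 3 | (1R,5R)-5-(dimethoxymethyl)bicyclo[3.1.0]hexan-2-one | COC(OC)[C@@]12CCC(=O)[C@@H]1C2
F6 | step 11 | 4β,6α-O-(di-tert-butylsilanediyl)dauc-8(14)-ene-4β,6α,10α-triol | O[C@@H]1CC(=C)C[C@H](O[Si]3(C(C)(C)C)C(C)(C)C)[C@@H]2[C@]1(C)CC[C@@]2(O3)C(C)C
F7 | step 11 | 4β,6α-O-(di-tert-butylsilanediyl)-4β,6α-dihydroxydauc-8(14)-en-10-one | O=C1CC(=C)C[C@H](O[Si]3(C(C)(C)C)C(C)(C)C)[C@@H]2[C@]1(C)CC[C@@]2(O3)C(C)C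
F8 | step 11 | 4β,6α-O-(di-tert-butylsilanediyl)-4β,6α-dihydroxydauc-8-en-10-one | O=C1C=C(C)C[C@H](O[Si]3(C(C)(C)C)C(C)(C)C)[C@@H]2[C@]1(C)CC[C@@]2(O3)C(C)C
F9 | step 11 | 4β,6α-O-(di-tert-butylsilanediyl)dauc-8-ene-4β,6α,10α-triol | O[C@@H]1C=C(C)C[C@H](O[Si]3(C(C)(C)C)C(C)(C)C)[C@@H]2[C@]1(C)CC[C@@]2(O3)C(C)C
F10 | step 11 | 10α-angeloyloxy-4β,6α-O-(di-tert-butylsilanediyl)dauc-8-ene-4β,6α-diol | C/C=C(/C)C(=O)O[C@@H]1C=C(C)C[C@H](O[Si]3(C(C)(C)C)C(C)(C)C)[C@@H]2[C@]1(C)CC[C@@]2(O3)C(C)C
F11 | step 11 | 10α-angeloyloxydauc-8-ene-4β,6α-diol | C/C=C(/C)C(=O)O[C@@H]1C=C(C)C[C@H](O)[C@@H]2[C@]1(C)CC[C@@]2(O)C(C)C
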